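**Plan**

1. Retrosynthesis first cuts the interflavanoid bond C4–C2′. The lower unit is (+)-dihydrorobinetin, bought with its ring and both stereocentres.
2. In the same operation the pyran ring of the upper unit is contracted: the C2–C3 bond is broken and C2 is rejoined to C4, which leads back to an O-acylated cis-2-aryl-2,3-dihydrobenzofuran-3-carbaldehyde. This is then cut at C2–C3 of the furan ring (Rh-carbene C–H insertion), and further back to a diazo ester, an aryl bromide and a benzylic aryl ether.
3. Forward order: ring A ether, aryl glyoxylate, diazo ester, five-membered O-ring by C–H insertion, one-carbon ring enlargement to the pyran ring with C4–C2′ bond formation, removal of the chloroacetyl helper, hydrogenolysis.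
4. Enabling feature: C4 is benzylic to ring A, whose O7 (para) and O1 (ortho) stabilise a flavan-4-yl cation. C2 is an α-oxygenated benzylic carbon and migrates easily. With an acyl group on O3 the former formyl carbon is a high-energy acyloxycarbenium trigger, so the acylated 3-formyl-dihydrobenzofuran is a latent flavan-4-yl cation.
5. Stereochemistry: C2 and the cis geometry come from the chiral Rh(II) catalyst. C3 is relayed from that cis geometry in the 1,2-shift, and C4 is set by anti attack on the 3,4-acyloxonium ion. C2 and C3 of the lower unit are purchased.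

Key step: step 6

Remark: compounds 1, 2 and 9 are taken as purchasable, and the enantiomer of the Rh(II) catalyst in step 4 is the one that leads to the (2S,3R) ester.

**Step 1**
Reactants: 1 5-(benzyloxy)-2-bromophenol; 2 [3,4,5-tris(benzyloxy)phenyl]methanol
Product: 3 4-(benzyloxy)-1-bromo-2-{[3,4,5-tris(benzyloxy)phenyl]methoxy}benzene
Conditions: PPh3, DIAD, THF, 0 °C to rt
Reagents that add atoms: none
Why: Mitsunobu etherification of an acidic phenol with a primary benzylic alcohol should give the aryl benzyl ether under neutral conditions; no stereocentre is formed.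

**Step 2**
Reactants: 3 4-(benzyloxy)-1-bromo-2-{[3,4,5-tris(benzyloxy)phenyl]methoxy}benzene
Product: 4 methyl 2-(4-(benzyloxy)-2-{[3,4,5-tris(benzyloxy)phenyl]methoxy}phenyl)-2-oxoacetate
Conditions: n-BuLi, THF, −78 °C; cannulated into dimethyl oxalate (2 equiv), THF, −78 °C; aq. NH4Cl
Reagents that add atoms: dimethyl oxalate, COC(=O)C(=O)OC
Why: Bromine–lithium exchange followed by acylation of the aryllithium with a dialkyl oxalate (aryl glyoxylate synthesis) should stop at the keto ester on inverse addition, and the low temperature should prevent anion transfer to the benzylic OCH2 group.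

**Step 3**
Reactants: 4 methyl 2-(4-(benzyloxy)-2-{[3,4,5-tris(benzyloxy)phenyl]methoxy}phenyl)-2-oxoacetate
Product: 6 methyl 2-diazo-2-(4-(benzyloxy)-2-{[3,4,5-tris(benzyloxy)phenyl]methoxy}phenyl)acetate, via tosylhydrazone 5 (not isolated)
Conditions: TsNHNH2, toluene, 80 °C; concentrate; DBU, CH2Cl2, rt
Reagents that add atoms: p-toluenesulfonyl hydrazide, Cc1ccc(cc1)S(=O)(=O)NN
Why: Hydrazone formation at the activated keto group and Bamford–Stevens loss of sulfinate should give the donor/acceptor aryldiazoacetate; no stereocentre is formed.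

**Step 4**
Reactants: 6 methyl 2-diazo-2-(4-(benzyloxy)-2-{[3,4,5-tris(benzyloxy)phenyl]methoxy}phenyl)acetate
Product: 7 methyl (2S,3R)-6-(benzyloxy)-2-[3,4,5-tris(benzyloxy)phenyl]-2,3-dihydro-1-benzofuran-3-carboxylate (2,3-cis)
Conditions: Rh2(S-PTTL)4 or its antipode (1 mol %), toluene, −60 °C
Reagents that add atoms: none
Why: Intramolecular 1,5 C–H insertion of the Rh(II) carbene into the benzylic ether C–H closes the dihydrofuran ring; chiral N-phthaloyl-tert-leucinate rhodium carboxylates are known to give cis-2-aryl-3-alkoxycarbonyl-2,3-dihydrobenzofurans enantioselectively, so C2 and C3 are both set by the catalyst.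

**Step 5**
Reactants: 7 methyl (2S,3R)-6-(benzyloxy)-2-[3,4,5-tris(benzyloxy)phenyl]-2,3-dihydro-1-benzofuran-3-carboxylate
Product: 8 (2S,3R)-6-(benzyloxy)-2-[3,4,5-tris(benzyloxy)phenyl]-2,3-dihydro-1-benzofuran-3-carbaldehyde (2,3-cis)
Conditions: DIBAL-H (1.1 equiv), CH2Cl2, −78 °C; MeOH, then aq. Rochelle salt; used at once without chromatography
Reagents that add atoms: none
Why: Partial reduction of a methyl ester by DIBAL-H goes through a tetrahedral aluminium hemiacetal that is stable at −78 °C; no stereocentre is formed, and the epimerisable cis aldehyde is not purified on silica.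

**Step 6**
Reactants: 8 (2S,3R)-6-(benzyloxy)-2-[3,4,5-tris(benzyloxy)phenyl]-2,3-dihydro-1-benzofuran-3-carbaldehyde; 9 (+)-dihydrorobinetin, (2R,3R)-3,7-dihydroxy-2-(3,4,5-trihydroxyphenyl)chroman-4-one
Product: 12 3-O-chloroacetyl-7,3′,4′,5′-tetra-O-benzylrobinetinidol-(4α→2′)-dihydrorobinetin, via gem-bis(chloroacetate) 10 (not isolated), via flavan-4-yl cation 11 (not isolated)
Conditions: (ClCH2CO)2O (1.1 equiv), Bi(OTf)3 (5 mol %), CH2Cl2, −20 °C; then added slowly to 9 (3 equiv) in HFIP, 0 °C
Reagents that add atoms: chloroacetic anhydride, ClCC(=O)OC(=O)CCl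
Why: Proposed new method: O-acylation of the aldehyde gives the gem-bis(chloroacetate) 10, and Lewis-acid loss of one chloroacetate should be assisted by a suprafacial 1,2-shift of C2 (an α-oxygenated benzylic carbon, migrating with retention) from C3 of the dihydrobenzofuran to the acyloxycarbenium carbon, so that the five-membered O1–C2–C3–C3a–C7a ring becomes the six-membered pyran ring and the charge arrives at the new C4, benzylic to ring A and stabilised by O7 (para), O1 (ortho) and the neighbouring 3-acyloxy group (cation 11, bridged as a cis-fused dioxolanylium ion), which C2′ of the pyrogallol ring of 9 then attacks. The closest known reaction types are the first step of the acid-catalysed aldehyde–ketone (retro-pinacol) rearrangement, which is formally the reverse of the pinacol-type ring contraction of chroman-3,4-diol derivatives to 2,3-dihydrobenzofuran-3-carbaldehydes, and the biomimetic capture of flavan-4-yl cations by phenols, with 1,2-trans control by a participating ester as in glycosylation. No ring is closed by cyclisation: the pyran ring arises by one-carbon ring enlargement (the former formyl carbon is inserted between C2 and C4 as C3), and only the transient dioxolanylium ring forms by five-membered neighbouring-group closure. C3 is controlled by the cis geometry of 8, because in the staggered rotamer with the acylal hydrogen anti to H3 the chloroacetate that stays lies anti to C3a and ends trans to the 2-aryl group after the shift, and C4 is controlled by anti opening of the acyloxonium ion (3,4-trans). The step needs the shift to win over intermolecular attack at the acylal carbon and over hydride or aryl migration; the acyl group on oxygen should secure this, because an acyloxycarbenium ion lies far above the flavan-4-yl cation (whereas alkoxycarbenium ions make the contraction the normal direction), and the reactive rotamer has no leaving group anti to H3. It also needs C2′ of 9 to react in preference to ring A of 9 (deactivated by the C4 carbonyl) and to ring A of the electrophile, which the excess of 9 and the slow addition should secure.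

**Step 7**
Reactants: 12 3-O-chloroacetyl-7,3′,4′,5′-tetra-O-benzylrobinetinidol-(4α→2′)-dihydrorobinetin
Product: 13 7,3′,4′,5′-tetra-O-benzylrobinetinidol-(4α→2′)-dihydrorobinetin
Conditions: thiourea, 2,6-lutidine, MeOH/THF, 50 °C, under Ar
Reagents that add atoms: none
Why: Chloroacetate cleavage by thiourea (S-alkylation at CH2Cl, then intramolecular aminolysis to pseudothiohydantoin) should free the hindered 3-hydroxyl under near-neutral conditions that the dihydroflavonol and the free phenols tolerate, and it is done before hydrogenolysis because of the C–Cl bond; no stereocentre is touched.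

**Step 8**
Reactants: 13 7,3′,4′,5′-tetra-O-benzylrobinetinidol-(4α→2′)-dihydrorobinetin
Product: 14 robinetinidol-(4α→2′)-dihydrorobinetin (target)
Conditions: H2 (1 atm), 10% Pd/C, THF/MeOH, rt
Reagents that add atoms: none
Why: Catalytic hydrogenolysis should remove the four aryl benzyl ethers, while the C4 ketone of the lower unit (a vinylogous acid with 7-OH), the diaryl-substituted C4–C2′ bond and all five stereocentres are left untouched.

**Compound list**

1 | 5-(benzyloxy)-2-bromophenol | Oc1cc(OCc2ccccc2)ccc1Br | starting material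
2 | [3,4,5-tris(benzyloxy)phenyl]methanol | OCc1cc(OCc2ccccc2)c(OCc2ccccc2)c(OCc2ccccc2)c1 | starting material
3 | 4-(benzyloxy)-1-bromo-2-{[3,4,5-tris(benzyloxy)phenyl]methoxy}benzene | Brc1ccc(OCc2ccccc2)cc1OCc1cc(OCc2ccccc2)c(OCc2ccccc2)c(OCc2ccccc2)c1 | intermediate
4 | methyl 2-(4-(benzyloxy)-2-{[3,4,5-tris(benzyloxy)phenyl]methoxy}phenyl)-2-oxoacetate | COC(=O)C(=O)c1ccc(OCc2ccccc2)cc1OCc1cc(OCc2ccccc2)c(OCc2ccccc2)c(OCc2ccccc2)c1 | intermediate
5 | N-tosylhydrazone of 4 | COC(=O)C(=NNS(=O)(=O)c1ccc(C)cc1)c1ccc(OCc2ccccc2)cc1OCc1cc(OCc2ccccc2)c(OCc2ccccc2)c(OCc2ccccc2)c1 | intermediate (not isolated)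
6 | methyl 2-diazo-2-(4-(benzyloxy)-2-{[3,4,5-tris(benzyloxy)phenyl]methoxy}phenyl)acetate | COC(=O)C(=[N+]=[N-])c1ccc(OCc2ccccc2)cc1OCc1cc(OCc2ccccc2)c(OCc2ccccc2)c(OCc2ccccc2)c1 | intermediate
7 | methyl (2S,3R)-6-(benzyloxy)-2-[3,4,5-tris(benzyloxy)phenyl]-2,3-dihydro-1-benzofuran-3-carboxylate (cis) | COC(=O)[C@@H]1c2ccc(OCc3ccccc3)cc2O[C@@H]1c1cc(OCc2ccccc2)c(OCc2ccccc2)c(OCc2ccccc2)c1 | intermediate
8 | (2S,3R)-6-(benzyloxy)-2-[3,4,5-tris(benzyloxy)phenyl]-2,3-dihydro-1-benzofuran-3-carbaldehyde (cis) | O=C[C@@H]1c2ccc(OCc3ccccc3)cc2O[C@@H]1c1cc(OCc2ccccc2)c(OCc2ccccc2)c(OCc2ccccc2)c1 | intermediate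
9 | (+)-dihydrorobinetin, (2R,3R)-3,7-dihydroxy-2-(3,4,5-trihydroxyphenyl)chroman-4-one | O=C1c2ccc(O)cc2O[C@H](c2cc(O)c(O)c(O)c2)[C@H]1O | starting material
10 | {(2S,3R)-6-(benzyloxy)-2-[3,4,5-tris(benzyloxy)phenyl]-2,3-dihydro-1-benzofuran-3-yl}methylene bis(chloroacetate) | ClCC(=O)OC(OC(=O)CCl)[C@@H]1c2ccc(OCc3ccccc3)cc2O[C@@H]1c1cc(OCc2ccccc2)c(OCc2ccccc2)c(OCc2ccccc2)c1 | intermediate (not isolated)
11 | (2R,3S)-7-(benzyloxy)-3-(chloroacetoxy)-2-[3,4,5-tris(benzyloxy)phenyl]chroman-4-ylium (flavan-4-yl cation, bridged as the cis-fused 3,4-dioxolanylium ion) | [CH+]1c2ccc(OCc3ccccc3)cc2O[C@H](c2cc(OCc3ccccc3)c(OCc3ccccc3)c(OCc3ccccc3)c2)[C@H]1OC(=O)CCl | intermediate (not isolated)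
12 | 3-O-chloroacetyl-7,3′,4′,5′-tetra-O-benzylrobinetinidol-(4α→2′)-dihydrorobinetin; upper unit (2R,3S,4S), lower unit (2R,3R) | O=C1c2ccc(O)cc2O[C@H](c2cc(O)c(O)c(O)c2[C@@H]2c3ccc(OCc4ccccc4)cc3O[C@H](c3cc(OCc4ccccc4)c(OCc4ccccc4)c(OCc4ccccc4)c3)[C@H]2OC(=O)CCl)[C@H]1O | intermediate
13 | 7,3′,4′,5′-tetra-O-benzylrobinetinidol-(4α→2′)-dihydrorobinetin; upper unit (2R,3S,4S), lower unit (2R,3R) | O=C1c2ccc(O)cc2O[C@H](c2cc(O)c(O)c(O)c2[C@@H]2c3ccc(OCc4ccccc4)cc3O[C@H](c3cc(OCc4ccccc4)c(OCc4ccccc4)c(OCc4ccccc4)c3)[C@H]2O)[C@H]1O | intermediate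
14 | (2R,3R)-3,7-dihydroxy-2-{3,4,5-trihydroxy-2-[(2R,3S,4S)-3,7-dihydroxy-2-(3,4,5-trihydroxyphenyl)chroman-4-yl]phenyl}chroman-4-one | O=C1c2ccc(O)cc2O[C@H](c2cc(O)c(O)c(O)c2[C@@H]2c3ccc(O)cc3O[C@H](c3cc(O)c(O)c(O)c3)[C@H]2O)[C@H]1O | target

Total step count: 8. Longest linear sequence: 8 steps (1 to 14).

**Steps most likely to fail**

Step 6 (Proposed new method). The 1,2-shift may lose to attack of the phenol at the acylal carbon, to hydride migration from C3 followed by aromatisation of the furan ring, or to self-condensation through ring A. Epimerisation of 8 before acylation would also send material into the 2,3-cis series. The fallback uses known chemistry, sets out from 9 and comes back at 14. A portion of 9 is reduced with NaBH4 in ethanol to the flavan-3,4-diol (2R,3S,4R)-leucorobinetinidin F1. F1 is then condensed with an excess of 9 in 0.1 M aqueous HCl at room temperature, where the 2,3-trans flavan-4-yl cation should be captured by C2′ of 9 anti to the 3-hydroxyl, giving 14 without protecting groups. In this fallback the pyran ring of the upper unit is taken over from 9 and is not made by ring enlargement.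

Step 4. A stepwise hydride-transfer pathway at the very electron-rich benzylic ether may erode the cis selectivity and the enantiomeric purity. The fallback sets out from 6 and comes back at 7. The diazo ester 6 is decomposed with an achiral rhodium(II) carboxylate (Rh2(OPiv)4, CH2Cl2) and any trans isomer is removed on silica. The racemic cis ester, that is 7 together with its enantiomer methyl (2R,3S)-6-(benzyloxy)-2-[3,4,5-tris(benzyloxy)phenyl]-2,3-dihydro-1-benzofuran-3-carboxylate F2, is resolved by preparative chromatography on a chiral stationary phase, and 7 continues into step 5.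

Step 5. Over-reduction, or epimerisation of the α-aryl aldehyde at C3 to the trans isomer on the aluminium Lewis acid or during isolation, may occur. The fallback sets out from 7 and comes back at 8. Ester 7 is reduced completely with LiAlH4 (THF, 0 °C) to the configurationally stable cis alcohol {(2S,3S)-6-(benzyloxy)-2-[3,4,5-tris(benzyloxy)phenyl]-2,3-dihydro-1-benzofuran-3-yl}methanol F3, which can be purified. F3 is then oxidised with Dess–Martin periodinane (NaHCO3, CH2Cl2, 0 °C) immediately before step 6.

**Further compounds**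

F1 | step 6 | (2R,3S,4R)-2-(3,4,5-trihydroxyphenyl)chromane-3,4,7-triol (leucorobinetinidin) | O[C@@H]1c2ccc(O)cc2O[C@H](c2cc(O)c(O)c(O)c2)[C@H]1O
F2 | step 4 | methyl (2R,3S)-6-(benzyloxy)-2-[3,4,5-tris(benzyloxy)phenyl]-2,3-dihydro-1-benzofuran-3-carboxylate | COC(=O)[C@H]1c2ccc(OCc3ccccc3)cc2O[C@H]1c1cc(OCc2ccccc2)c(OCc2ccccc2)c(OCc2ccccc2)c1
F3 | step 5 | {(2S,3S)-6-(benzyloxy)-2-[3,4,5-tris(benzyloxy)phenyl]-2,3-dihydro-1-benzofuran-3-yl}methanol | OC[C@@H]1c2ccc(OCc3ccccc3)cc2O[C@@H]1c1cc(OCc2ccccc2)c(OCc2ccccc2)c(OCc2ccccc2)c1
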